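**Retrosynthetic overview**

- Feature: the benzene ring C3a–C4–C5–C6–C7–C7a carries oxygen on C5 and C7 (1,3 to each other) and the C1 carboxyl carbon on C7a, which lies between C7 and C3a; C3a bears the C3 carbinol. This is the pattern of a 2-carbomethoxycyclohexane-1,3-dione with its side chain on the neighbouring ring carbon.
- Lactone ring (closed last): the O2–C1 bond forms by acid lactonisation during global deprotection of a methyl 2-methoxy-4-(methoxymethoxy)-6-(1-silyloxyalkyl)benzoate; O7 is methylated while O5 is held as its MOM ether.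
- Arene: dehydrogenation of a methyl 6-alkyl-2,4-dioxocyclohexane-1-carboxylate, the only carbocycle and the first ring formed.
- Carbocycle: Michael–Dieckmann annulation of methyl acetoacetate with a methyl (E)-4-silyloxy-2-enoate, forming C7a–C3a and then C6–C5.
- Enoate: D-proline α-aminoxylation and Horner–Wadsworth–Emmons olefination of an aldehyde (sets C3); the aldehyde comes by ozonolysis from the ketal of a ketone made from the Weinreb amide of (S)-γ-valerolactone (brings C13′) and dodec-11-enylmagnesium bromide.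

Key step: step 9

Remark on numbering: ring atoms are numbered as in the phthalide (C1 lactone carbonyl, O2, C3 carbinol, C3a–C7a benzene ring); side-chain atoms are primed, C1′ being bonded to C3. TBS = tert-butyldimethylsilyl, MOM = methoxymethyl.

Remark on the chemistry: the target is taken as the open-chain γ-hydroxy ketone as drawn, which is expected to prevail over its five-membered lactol after neutral aqueous work-up.

**Route**

Step 1
Reactants: 1 (S)-γ-valerolactone
Product: 2 (4S)-4-hydroxy-N-methoxy-N-methylpentanamide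
Conditions: MeNH(OMe)·HCl, AlMe3, CH2Cl2, 0 °C to rt; used crude
Reagents that add atoms: N,O-dimethylhydroxylamine hydrochloride, Cl.CNOC
Why: Weinreb aminolysis of the lactone by the aluminium amide formed in the flask opens the ring at the acyl carbon only, so the C–O bond of the stereocentre is untouched and the (S) configuration of 1 (future C13′) is carried over.

Step 2
Reactants: 2 (4S)-4-hydroxy-N-methoxy-N-methylpentanamide
Product: 3 (4S)-4-(tert-butyldimethylsilyloxy)-N-methoxy-N-methylpentanamide
Conditions: TBSCl, imidazole, DMF, rt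
Reagents that add atoms: tert-butyldimethylsilyl chloride, CC(C)(C)[Si](C)(C)Cl
Why: Imidazole-mediated O-silylation of the secondary alcohol is routine and also blocks relactonisation of the γ-hydroxy amide.

Step 3
Reactants: 3 (4S)-4-(tert-butyldimethylsilyloxy)-N-methoxy-N-methylpentanamide; 4 12-bromododec-1-ene
Product: 6 (2S)-2-(tert-butyldimethylsilyloxy)heptadec-16-en-5-one, via dodec-11-en-1-ylmagnesium bromide 5 (not isolated)
Conditions: 4, Mg, THF, 45 °C; then 3, THF, 0 °C to rt
Reagents that add atoms: none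
Why: Weinreb ketone synthesis, in which the chelated tetrahedral magnesium adduct resists a second addition of the primary Grignard reagent and collapses to the ketone only on aqueous work-up.

Step 4
Reactants: 6 (2S)-2-(tert-butyldimethylsilyloxy)heptadec-16-en-5-one
Product: 7 2-[(3S)-3-(tert-butyldimethylsilyloxy)butyl]-2-(dodec-11-en-1-yl)-1,3-dioxolane
Conditions: TMSOCH2CH2OTMS, TMSOTf (5 mol%), CH2Cl2, −78 to −20 °C; pyridine quench
Reagents that add atoms: 1,2-bis(trimethylsilyloxy)ethane, C[Si](C)(C)OCCO[Si](C)(C)C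
Why: Noyori ketalisation runs at low temperature without free protic acid, so the secondary silyl ether and the alkene should survive while the ketone is masked against the enolate, ozone and selenium chemistry ahead.

Step 5
Reactants: 7 2-[(3S)-3-(tert-butyldimethylsilyloxy)butyl]-2-(dodec-11-en-1-yl)-1,3-dioxolane
Product: 8 11-{2-[(3S)-3-(tert-butyldimethylsilyloxy)butyl]-1,3-dioxolan-2-yl}undecanal
Conditions: O3, CH2Cl2, −78 °C; then PPh3, −78 °C to rt
Reagents that add atoms: ozone, [O-][O+]=O
Why: Ozonolysis of the monosubstituted alkene with reductive work-up gives the aldehyde with loss of the terminal carbon, and ketone ketals and alkyl silyl ethers tolerate ozone at −78 °C.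

Step 6
Reactants: 8 11-{2-[(3S)-3-(tert-butyldimethylsilyloxy)butyl]-1,3-dioxolan-2-yl}undecanal; 9 trimethyl phosphonoacetate
Product: 11 methyl (2E,4S,17S)-4-(anilinooxy)-17-(tert-butyldimethylsilyloxy)-14,14-(ethylenedioxy)octadec-2-enoate, via α-aminoxy aldehyde 10 (not isolated)
Conditions: PhNO (1.0 equiv), D-proline (30 mol%), MeCN, −20 °C; then 9, LiCl, DBU, MeCN, 0 °C
Reagents that add atoms: nitrosobenzene, O=Nc1ccccc1
Why: Proline-catalysed α-aminoxylation (O-selective nitroso aldol reaction of the enamine) is followed in the same flask by Horner–Wadsworth–Emmons olefination under Masamune–Roush conditions; the carboxylic acid of D-proline delivers nitrosobenzene to one face of the E-enamine, which for the D-catalyst should set the (S) configuration at the future C3, and the stabilised phosphonate gives the E-enoate.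

Step 7
Reactants: 11 methyl (2E,4S,17S)-4-(anilinooxy)-17-(tert-butyldimethylsilyloxy)-14,14-(ethylenedioxy)octadec-2-enoate
Product: 12 methyl (2E,4S,17S)-17-(tert-butyldimethylsilyloxy)-14,14-(ethylenedioxy)-4-hydroxyoctadec-2-enoate
Conditions: Cu(OAc)2·H2O (30 mol%), MeOH, rt
Reagents that add atoms: none
Why: Cu(OAc)2-catalysed cleavage of the weak N–O bond of the O-alkyl-N-arylhydroxylamine frees the γ-hydroxy enoate under neutral conditions that leave the alkene geometry, the ketal and the silyl ether alone.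

Step 8
Reactants: 12 methyl (2E,4S,17S)-17-(tert-butyldimethylsilyloxy)-14,14-(ethylenedioxy)-4-hydroxyoctadec-2-enoate
Product: 13 methyl (2E,4S,17S)-4,17-bis(tert-butyldimethylsilyloxy)-14,14-(ethylenedioxy)octadec-2-enoate
Conditions: TBSCl, imidazole, DMF, rt
Reagents that add atoms: tert-butyldimethylsilyl chloride, CC(C)(C)[Si](C)(C)Cl
Why: Imidazole-mediated O-silylation of the allylic alcohol uses a base too weak to remove the γ-hydrogen of the enoate, so geometry and configuration should be retained.

Step 9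
Reactants: 13 methyl (2E,4S,17S)-4,17-bis(tert-butyldimethylsilyloxy)-14,14-(ethylenedioxy)octadec-2-enoate; 14 methyl acetoacetate
Product: 16 methyl 6-[(1S,14S)-1,14-bis(tert-butyldimethylsilyloxy)-11,11-(ethylenedioxy)pentadecyl]-2,4-dioxocyclohexane-1-carboxylate (mixture of ring epimers/enol tautomers), via acyclic Michael adduct 15 (not isolated)
Conditions: 14 (1.3 equiv), NaOMe (1.2 equiv), MeOH, 25 °C then reflux; cold 0.5 M HCl to pH 4, rapid extraction
Reagents that add atoms: none
Why: The sodium enolate of 14 adds through its central carbon (future C7a) to the β-carbon of the enoate (future C3a), and after proton transfer the methyl-ketone enolate (future C6) attacks the former enoate ester carbon (future C5) with loss of methoxide. This is the classical acetoacetate Michael–Dieckmann route to dihydroresorcylates (6-alkyl-2,4-dioxocyclohexanecarboxylates). The carbocycle closes in a 6-(enolendo)-exo-trig Claisen step, the only one open to adduct 15 because every other enolate–carbonyl pairing would give a four-membered ring, and deprotonation of the 1,3-dione makes the closure irreversible. The two new ring stereocentres (C3a and C7a) are not controlled and need not be, since both become sp2 on aromatisation, while the C3 carbinol is a spectator. The step needs alkylation of the acetoacetate at its central carbon before any Claisen chemistry, which the soft stabilised enolate and the activated enoate secure, and it needs the γ-hydrogen of 13 to stay in place, which is served by keeping 14 in excess over NaOMe so that the base present during conjugate addition is the weakly basic acetoacetate enolate; once C3a is sp3 the silyloxy group is not β to any carbanion and can neither eliminate nor epimerise.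

Step 10
Reactants: 16 methyl 6-[(1S,14S)-1,14-bis(tert-butyldimethylsilyloxy)-11,11-(ethylenedioxy)pentadecyl]-2,4-dioxocyclohexane-1-carboxylate
Product: 19 methyl 6-[(1S,14S)-1,14-bis(tert-butyldimethylsilyloxy)-11,11-(ethylenedioxy)pentadecyl]-2,4-dihydroxybenzoate, via C7a phenylselenide 17 (not isolated), via selenoxide 18 (not isolated)
Conditions: LiN(iPr)2 (2.3 equiv), THF, −78 to −40 °C; PhSeBr (1.05 equiv), −78 °C; then 30% H2O2, pyridine, CH2Cl2, 0 °C to rt
Reagents that add atoms: none
Why: Dehydrogenation by α-selenenylation and selenoxide syn-elimination: the dianion of the β-keto ester/1,3-dione should be selenenylated at its most basic carbon (the ester-bearing ring carbon, future C7a) anti to the bulky C3a substituent and hence syn to H3a, the selenoxide eliminates to the C7a=C3a alkene, and the resulting dienone tautomerises to the resorcylate under base/neutral conditions that spare both silyl ethers and the ketal (selenenylation at the future C4 would lead to the same arene).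

Step 11
Reactants: 19 methyl 6-[(1S,14S)-1,14-bis(tert-butyldimethylsilyloxy)-11,11-(ethylenedioxy)pentadecyl]-2,4-dihydroxybenzoate
Product: 20 methyl 6-[(1S,14S)-1,14-bis(tert-butyldimethylsilyloxy)-11,11-(ethylenedioxy)pentadecyl]-2-hydroxy-4-(methoxymethoxy)benzoate
Conditions: MOMCl (1.1 equiv), iPr2NEt, CH2Cl2, 0 °C
Reagents that add atoms: chloromethyl methyl ether, COCCl
Why: Chemoselective O-alkylation (Williamson type): the 4-hydroxyl, para to the ester, is the more acidic and is not hydrogen-bonded, whereas the 2-hydroxyl is held in a chelate with the ester carbonyl, so one equivalent of MOMCl should alkylate only the future C5 oxygen.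

Step 12
Reactants: 20 methyl 6-[(1S,14S)-1,14-bis(tert-butyldimethylsilyloxy)-11,11-(ethylenedioxy)pentadecyl]-2-hydroxy-4-(methoxymethoxy)benzoate
Product: 21 methyl 6-[(1S,14S)-1,14-bis(tert-butyldimethylsilyloxy)-11,11-(ethylenedioxy)pentadecyl]-2-methoxy-4-(methoxymethoxy)benzoate
Conditions: MeI, K2CO3, DMF, 40 °C
Reagents that add atoms: iodomethane, CI
Why: Williamson methylation of the remaining chelated phenol (future C7 oxygen) under carbonate conditions, to which the aryl MOM ether, the alkyl silyl ethers, the ketal and the methyl ester are inert.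

Step 13
Reactants: 21 methyl 6-[(1S,14S)-1,14-bis(tert-butyldimethylsilyloxy)-11,11-(ethylenedioxy)pentadecyl]-2-methoxy-4-(methoxymethoxy)benzoate
Product: 23 (3S)-5-hydroxy-3-[(13S)-13-hydroxy-10-oxotetradecyl]-7-methoxy-2-benzofuran-1(3H)-one (CNP0341577.2), via seco hydroxy ester 22 (not isolated)
Conditions: 3 M aq. HCl–THF (1:3), 45 °C
Reagents that add atoms: water, O
Why: Acid-catalysed global hydrolysis removes the MOM acetal, both silyl ethers and the dioxolane, and the freed benzylic hydroxyl closes onto the neighbouring methyl ester (5-exo-trig lactonisation to the phthalide); the carbinol carbon is meta to both ring oxygens and ortho to the carbonyl, so no benzylic cation should form and the C3 configuration should hold.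

**Compound list**

1 | (S)-γ-valerolactone [(5S)-5-methyloxolan-2-one] | C[C@H]1CCC(=O)O1 | starting material
2 | (4S)-4-hydroxy-N-methoxy-N-methylpentanamide | C[C@H](O)CCC(=O)N(C)OC | intermediate
3 | (4S)-4-(tert-butyldimethylsilyloxy)-N-methoxy-N-methylpentanamide | C[C@H](O[Si](C)(C)C(C)(C)C)CCC(=O)N(C)OC | intermediate
4 | 12-bromododec-1-ene | C=CCCCCCCCCCCBr | starting material
5 | dodec-11-en-1-ylmagnesium bromide | C=CCCCCCCCCCC[Mg]Br | intermediate (not isolated)
6 | (2S)-2-(tert-butyldimethylsilyloxy)heptadec-16-en-5-one | C[C@H](O[Si](C)(C)C(C)(C)C)CCC(=O)CCCCCCCCCCC=C | intermediate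
7 | 2-[(3S)-3-(tert-butyldimethylsilyloxy)butyl]-2-(dodec-11-en-1-yl)-1,3-dioxolane | C[C@H](O[Si](C)(C)C(C)(C)C)CCC1(OCCO1)CCCCCCCCCCC=C | intermediate
8 | 11-{2-[(3S)-3-(tert-butyldimethylsilyloxy)butyl]-1,3-dioxolan-2-yl}undecanal | C[C@H](O[Si](C)(C)C(C)(C)C)CCC1(OCCO1)CCCCCCCCCCC=O | intermediate
9 | trimethyl phosphonoacetate | COC(=O)CP(=O)(OC)OC | starting material
10 | (2S)-2-(anilinooxy)-11-{2-[(3S)-3-(tert-butyldimethylsilyloxy)butyl]-1,3-dioxolan-2-yl}undecanal | O=C[C@@H](ONc1ccccc1)CCCCCCCCCC1(OCCO1)CC[C@H](C)O[Si](C)(C)C(C)(C)C | intermediate (not isolated)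
11 | methyl (2E,4S,17S)-4-(anilinooxy)-17-(tert-butyldimethylsilyloxy)-14,14-(ethylenedioxy)octadec-2-enoate | COC(=O)/C=C/[C@@H](ONc1ccccc1)CCCCCCCCCC1(OCCO1)CC[C@H](C)O[Si](C)(C)C(C)(C)C | intermediate
12 | methyl (2E,4S,17S)-17-(tert-butyldimethylsilyloxy)-14,14-(ethylenedioxy)-4-hydroxyoctadec-2-enoate | COC(=O)/C=C/[C@@H](O)CCCCCCCCCC1(OCCO1)CC[C@H](C)O[Si](C)(C)C(C)(C)C | intermediate
13 | methyl (2E,4S,17S)-4,17-bis(tert-butyldimethylsilyloxy)-14,14-(ethylenedioxy)octadec-2-enoate | COC(=O)/C=C/[C@@H](O[Si](C)(C)C(C)(C)C)CCCCCCCCCC1(OCCO1)CC[C@H](C)O[Si](C)(C)C(C)(C)C | intermediate (key-step precursor)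
14 | methyl acetoacetate | COC(=O)CC(C)=O | starting material
15 | dimethyl 2-acetyl-3-[(1S,14S)-1,14-bis(tert-butyldimethylsilyloxy)-11,11-(ethylenedioxy)pentadecyl]pentanedioate (C2/C3 epimers) | COC(=O)CC(C(C(C)=O)C(=O)OC)[C@@H](O[Si](C)(C)C(C)(C)C)CCCCCCCCCC1(OCCO1)CC[C@H](C)O[Si](C)(C)C(C)(C)C | intermediate (not isolated)
16 | methyl 6-[(1S,14S)-1,14-bis(tert-butyldimethylsilyloxy)-11,11-(ethylenedioxy)pentadecyl]-2,4-dioxocyclohexane-1-carboxylate (ring epimers, enol tautomers) | COC(=O)C1C(=O)CC(=O)CC1[C@@H](O[Si](C)(C)C(C)(C)C)CCCCCCCCCC2(OCCO2)CC[C@H](C)O[Si](C)(C)C(C)(C)C | intermediate (key-step product)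
17 | methyl 6-[(1S,14S)-1,14-bis(tert-butyldimethylsilyloxy)-11,11-(ethylenedioxy)pentadecyl]-2,4-dioxo-1-(phenylselanyl)cyclohexane-1-carboxylate | COC(=O)C1([Se]c2ccccc2)C(=O)CC(=O)CC1[C@@H](O[Si](C)(C)C(C)(C)C)CCCCCCCCCC3(OCCO3)CC[C@H](C)O[Si](C)(C)C(C)(C)C | intermediate (not isolated)
18 | methyl 6-[(1S,14S)-1,14-bis(tert-butyldimethylsilyloxy)-11,11-(ethylenedioxy)pentadecyl]-2,4-dioxo-1-(phenylseleninyl)cyclohexane-1-carboxylate | COC(=O)C1([Se](=O)c2ccccc2)C(=O)CC(=O)CC1[C@@H](O[Si](C)(C)C(C)(C)C)CCCCCCCCCC3(OCCO3)CC[C@H](C)O[Si](C)(C)C(C)(C)C | intermediate (not isolated)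
19 | methyl 6-[(1S,14S)-1,14-bis(tert-butyldimethylsilyloxy)-11,11-(ethylenedioxy)pentadecyl]-2,4-dihydroxybenzoate | COC(=O)c1c(O)cc(O)cc1[C@@H](O[Si](C)(C)C(C)(C)C)CCCCCCCCCC2(OCCO2)CC[C@H](C)O[Si](C)(C)C(C)(C)C | intermediate
20 | methyl 6-[(1S,14S)-1,14-bis(tert-butyldimethylsilyloxy)-11,11-(ethylenedioxy)pentadecyl]-2-hydroxy-4-(methoxymethoxy)benzoate | COC(=O)c1c(O)cc(OCOC)cc1[C@@H](O[Si](C)(C)C(C)(C)C)CCCCCCCCCC2(OCCO2)CC[C@H](C)O[Si](C)(C)C(C)(C)C | intermediate
21 | methyl 6-[(1S,14S)-1,14-bis(tert-butyldimethylsilyloxy)-11,11-(ethylenedioxy)pentadecyl]-2-methoxy-4-(methoxymethoxy)benzoate | COC(=O)c1c(OC)cc(OCOC)cc1[C@@H](O[Si](C)(C)C(C)(C)C)CCCCCCCCCC2(OCCO2)CC[C@H](C)O[Si](C)(C)C(C)(C)C | intermediate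
22 | methyl 6-[(1S,13S)-1,13-dihydroxy-10-oxotetradecyl]-4-hydroxy-2-methoxybenzoate | COC(=O)c1c(OC)cc(O)cc1[C@@H](O)CCCCCCCCCC(=O)CC[C@H](C)O | intermediate (not isolated)
23 | (3S)-5-hydroxy-3-[(13S)-13-hydroxy-10-oxotetradecyl]-7-methoxy-2-benzofuran-1(3H)-one | COc1cc(O)cc2c1C(=O)O[C@H]2CCCCCCCCCC(=O)CC[C@H](C)O | target

**Step count and risks**

Total step count: 13. Longest linear sequence: 13 steps, from (S)-γ-valerolactone 1; compounds 4, 9 and 14 enter as purchased reagents.

Steps most likely to fail:

1. Step 9 (key step). Conjugate addition to the γ-branched, γ-silyloxy enoate may be slow. Methoxide would then have time to remove the γ-hydrogen (vinylogous enolisation, which would erode the C3 configuration or move the double bond out of conjugation) or to cleave the acetyl group of the adduct by retro-Claisen reaction. The fallback sets out from aldehyde 8 and comes back at dione 16, building the same ring from an enone and a malonate. Aldehyde 8 is aminoxylated as in step 6 (through 10) and olefinated in the same flask with dimethyl (2-oxopropyl)phosphonate, LiCl and DBU to give (3E,5S,18S)-5-(anilinooxy)-18-(tert-butyldimethylsilyloxy)-15,15-(ethylenedioxy)nonadec-3-en-2-one F1. Cu(OAc)2 in MeOH then gives (3E,5S,18S)-18-(tert-butyldimethylsilyloxy)-15,15-(ethylenedioxy)-5-hydroxynonadec-3-en-2-one F2, and TBSCl/imidazole gives (3E,5S,18S)-5,18-bis(tert-butyldimethylsilyloxy)-15,15-(ethylenedioxy)nonadec-3-en-2-one F3. The enone is a far better acceptor than the enoate, so dimethyl malonate with catalytic NaOMe in MeOH at 0 °C should add before any γ-deprotonation, giving dimethyl 2-[(2S,15S)-2,15-bis(tert-butyldimethylsilyloxy)-12,12-(ethylenedioxy)-1-(2-oxopropyl)hexadecyl]propanedioate F4. Heating F4 with one equivalent of NaOMe closes the ring by Claisen attack of the methyl-ketone enolate on a malonate ester (forming C6–C7 instead of C6–C5) and delivers 16.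

2. Step 10. Selenenylation may stray to the central dione carbon (C6) or to oxygen, may occur syn to the C3a substituent so that no syn hydrogen is available for elimination, or the arene may be selenated by the selenenic acid set free. The fallback sets out from 16 and comes back at target 23, using the classical halogenation–dehydrohalogenation aromatisation and accepting loss of the acid-labile groups. Dione 16 is treated with CuBr2 (2.0 equiv) and LiBr in MeCN at 0 °C to rt; the resorcylate 19 so formed, by then partly stripped by HBr, is not isolated but stirred with 3 M aq. HCl–THF to complete desilylation, deketalisation and lactonisation to (3S)-5,7-dihydroxy-3-[(13S)-13-hydroxy-10-oxotetradecyl]-2-benzofuran-1(3H)-one F5. The non-chelated 5-hydroxyl is then allylated with allyl bromide (1.05 equiv) and K2CO3 in acetone to give (3S)-5-(allyloxy)-7-hydroxy-3-[(13S)-13-hydroxy-10-oxotetradecyl]-2-benzofuran-1(3H)-one F6. Methylation with MeI and K2CO3 in DMF gives (3S)-5-(allyloxy)-3-[(13S)-13-hydroxy-10-oxotetradecyl]-7-methoxy-2-benzofuran-1(3H)-one F7, and Pd(PPh3)4 with morpholine in THF removes the allyl group to give 23.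

3. Step 13. Four hydrolyses and a lactonisation must all run to completion in one flask. Cleavage of the hindered benzylic silyl ether may lag, the formaldehyde released from the MOM group may hydroxymethylate the electron-rich ring, and the γ-hydroxy ketone may dehydrate to a dihydrofuran under prolonged heating. The fallback sets out from resorcylate 19 and comes back at 23, replacing MOM by a benzyl group removed separately by hydrogenolysis. BnBr (1.05 equiv) and K2CO3 in acetone give methyl 4-(benzyloxy)-6-[(1S,14S)-1,14-bis(tert-butyldimethylsilyloxy)-11,11-(ethylenedioxy)pentadecyl]-2-hydroxybenzoate F8. MeI and K2CO3 in DMF give methyl 4-(benzyloxy)-6-[(1S,14S)-1,14-bis(tert-butyldimethylsilyloxy)-11,11-(ethylenedioxy)pentadecyl]-2-methoxybenzoate F9. Aqueous HCl–THF at rt, with no formaldehyde present and with gentler heating possible, gives (3S)-5-(benzyloxy)-3-[(13S)-13-hydroxy-10-oxotetradecyl]-7-methoxy-2-benzofuran-1(3H)-one F10, which can be purified. H2 (1 atm) over Pd/C in EtOAc then gives 23.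

**Further compounds**

F1 | step 9 | (3E,5S,18S)-5-(anilinooxy)-18-(tert-butyldimethylsilyloxy)-15,15-(ethylenedioxy)nonadec-3-en-2-one | CC(=O)/C=C/[C@@H](ONc1ccccc1)CCCCCCCCCC1(OCCO1)CC[C@H](C)O[Si](C)(C)C(C)(C)C
F2 | step 9 | (3E,5S,18S)-18-(tert-butyldimethylsilyloxy)-15,15-(ethylenedioxy)-5-hydroxynonadec-3-en-2-one | CC(=O)/C=C/[C@@H](O)CCCCCCCCCC1(OCCO1)CC[C@H](C)O[Si](C)(C)C(C)(C)C
F3 | step 9 | (3E,5S,18S)-5,18-bis(tert-butyldimethylsilyloxy)-15,15-(ethylenedioxy)nonadec-3-en-2-one | CC(=O)/C=C/[C@@H](O[Si](C)(C)C(C)(C)C)CCCCCCCCCC1(OCCO1)CC[C@H](C)O[Si](C)(C)C(C)(C)C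
F4 | step 9 | dimethyl 2-[(2S,15S)-2,15-bis(tert-butyldimethylsilyloxy)-12,12-(ethylenedioxy)-1-(2-oxopropyl)hexadecyl]propanedioate | COC(=O)C(C(=O)OC)C(CC(C)=O)[C@@H](O[Si](C)(C)C(C)(C)C)CCCCCCCCCC1(OCCO1)CC[C@H](C)O[Si](C)(C)C(C)(C)C
F5 | step 10 | (3S)-5,7-dihydroxy-3-[(13S)-13-hydroxy-10-oxotetradecyl]-2-benzofuran-1(3H)-one | Oc1cc(O)cc2c1C(=O)O[C@H]2CCCCCCCCCC(=O)CC[C@H](C)O
F6 | step 10 | (3S)-5-(allyloxy)-7-hydroxy-3-[(13S)-13-hydroxy-10-oxotetradecyl]-2-benzofuran-1(3H)-one | Oc1cc(OCC=C)cc2c1C(=O)O[C@H]2CCCCCCCCCC(=O)CC[C@H](C)O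
F7 | step 10 | (3S)-5-(allyloxy)-3-[(13S)-13-hydroxy-10-oxotetradecyl]-7-methoxy-2-benzofuran-1(3H)-one | COc1cc(OCC=C)cc2c1C(=O)O[C@H]2CCCCCCCCCC(=O)CC[C@H](C)O
F8 | step 13 | methyl 4-(benzyloxy)-6-[(1S,14S)-1,14-bis(tert-butyldimethylsilyloxy)-11,11-(ethylenedioxy)pentadecyl]-2-hydroxybenzoate | COC(=O)c1c(O)cc(OCc2ccccc2)cc1[C@@H](O[Si](C)(C)C(C)(C)C)CCCCCCCCCC3(OCCO3)CC[C@H](C)O[Si](C)(C)C(C)(C)C
F9 | step 13 | methyl 4-(benzyloxy)-6-[(1S,14S)-1,14-bis(tert-butyldimethylsilyloxy)-11,11-(ethylenedioxy)pentadecyl]-2-methoxybenzoate | COC(=O)c1c(OC)cc(OCc2ccccc2)cc1[C@@H](O[Si](C)(C)C(C)(C)C)CCCCCCCCCC3(OCCO3)CC[C@H](C)O[Si](C)(C)C(C)(C)C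
F10 | step 13 | (3S)-5-(benzyloxy)-3-[(13S)-13-hydroxy-10-oxotetradecyl]-7-methoxy-2-benzofuran-1(3H)-one | COc1cc(OCc2ccccc2)cc2c1C(=O)O[C@H]2CCCCCCCCCC(=O)CC[C@H](C)O
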